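The rate constants were drawn at random within sensible limits; no experiment stands behind them.

I decided to follow the rate at which L is used, and to treat the radicals as a level that follows G.

    G → 2 X (k1 = 0.105 h⁻¹)
    L + Q → J + Q, rate k2*[Q]*[L] (k2 = 1.14 × 10⁷ L mol⁻¹ h⁻¹)
    L + X → Q + J (k3 = 36600 L mol⁻¹ s⁻¹)
    2 Q → Q2 (k4 = 1.9 × 10⁷ L mol⁻¹ s⁻¹)

L 0.30 M; G 0.33 mM; time 8.0 h

- average number of monomer units in a chain (living and dead chains, two that joined counted as one) at 8.0 h
- part of the L that has reacted at 8.0 h

- two of one species on the left: rate k times its square, two consumed each time
- the average divides the monomer in chains by the number of chains, living and dead together; two radicals that join make one chain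
- run time (flask): 8.0 h

I took every X as becoming Q, so that making and loss of Q balance (the steady-state approximation):

starting c(Q) = root of (decay constant of G × c(G) ÷ constant of the joining of Q) = 2.25 × 10⁻⁸ M

At that level Q turns over in about 1.17 s, and G has a half-life of 6.6 h, so the level can follow G. L is then used in a pseudo-first-order way, with a starting constant of 0.257 h⁻¹ and a starting rate of 0.0770 M h⁻¹.

Two things slow this rate. By 8.0 h, the fall of G, entering by its root, multiplies it by 0.657. For the end I reckoned the accumulated constant:

effective time = 2 × 0.343 ÷ decay constant of G = 6.53 h

exposure = starting constant × effective time = 1.68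

This exposure is the time integral of the pseudo-first-order constant. By the same time the loss of L multiplies the rate by exp(−exposure) = 0.187, so I expected 81.3 % of L to have reacted. I reckoned no chain length.

The forecast gave 81.3 % and 1300 units per chain, with a Q level that “decays as the initiator runs down”.

The flask gave 81.3 % and 1300 units per chain. At 2.15 h in the flask, L was used 740 times faster with Q than with X. Read as an exposure, the flask's 81.3 % is 1.68. The neighbour flask was charged with 2.0 × 10⁻⁴ M of G, its L charge and its time held as in the flask; with these held, the exposure I reckoned goes with the root of the G charge, which gives 1.30 and 72.7 % of L reacted. The neighbour flask gave 72.9 %, with 1920 units per chain.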